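Each vessel below took the same charge, and the question was how much of the exchanged complex stayed at one exchange.

| flask | starting complex | incoming ligand | leaving ligand | time | remark |
|---|---|---|---|---|---|
| oak | 0.050 M | 0.0250 M (fed, over 5.00 min) | 0.0250 M | 10 min | all but incoming ligand at the start; incoming ligand goes in evenly over 5.00 min, the run ends at 10 min |
| cedar | 0.050 M | 0.0250 M | 0.0250 M | 10 min | everything together in a closed stirred flask, run for 10 min |
| maple | 0.050 M | 0.0250 M | 0.0250 M |  | a single well-mixed tank run continuously and read at steady state, 10 min in it on average |
| birch | 0.050 M | 0.0250 M | 0.0250 M | 10 min | plug flow through a tube for 10 min, no back-mixing |

    starting complex + incoming ligand ⇌ leaving ligand + complex with one exchanged (K1 = 1.0, k1 = 0.076 M⁻¹ s⁻¹)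
    complex with one exchanged + incoming ligand ⇌ leaving ligand + complex with two exchanged (K2 = 0.42, k2 = 0.094 M⁻¹ s⁻¹)
    complex with two exchanged + incoming ligand ⇌ leaving ligand + complex with three exchanged (K3 = 0.60, k3 = 0.0033 M⁻¹ s⁻¹)
    complex with three exchanged + incoming ligand ⇌ leaving ligand + complex with four exchanged (K4 = 0.61, k4 = 0.031 M⁻¹ s⁻¹)
    starting complex ⇌ dormant form (K5 = 0.36, k5 = 4.6 × 10⁻⁴ s⁻¹)
    complex with one exchanged → over-reaction product (k6 = 4.5 × 10⁻⁷ s⁻¹)
    leaving ligand → by-product carried off (k7 = 9.6 × 10⁻⁴ s⁻¹)

- the set-up with the highest share of complex with one exchanged in all that became complex with one exchanged or complex with two exchanged or complex with three exchanged or complex with four exchanged, at the outlet or at the end ("none" if the first two lie within 2 percentage points) (oak / cedar / maple / birch / none)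
- share of complex with one exchanged in all that became complex with one exchanged or complex with two exchanged or complex with three exchanged or complex with four exchanged, at the outlet or at the end, oak
- share of complex with one exchanged in all that became complex with one exchanged or complex with two exchanged or complex with three exchanged or complex with four exchanged, at the outlet or at the end, cedar
- share of complex with one exchanged in all that became complex with one exchanged or complex with two exchanged or complex with three exchanged or complex with four exchanged, at the outlet or at the end, maple
- share of complex with one exchanged in all that became complex with one exchanged or complex with two exchanged or complex with three exchanged or complex with four exchanged, at the outlet or at the end, birch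

- the stated concentrations are those of everything mixed, before any reaction; amounts are the same in each set-up
- the feed brings no volume worth counting
- the share counts what is present at the end, not what went on to other products
- run time (oak): 10 min

I reckoned cedar first and drew its share against time. The share started at 100%, since complex with two exchanged forms from complex with one exchanged. Early on, their ratio climbed at half of k2 times the incoming ligand, 0.0705 min⁻¹.

The zero of my scale was the symmetric mixture. With incoming and leaving ligand equal, as charged, step 2 balanced at a ratio of K2, a share of 70.4%. But the mixture leaves that zero as it reacts. Incoming ligand is the limiting reagent, at half of the starting complex, and each exchange turns one incoming ligand into a leaving one. With K1 at 1.0, and with step 2 and step 5 neglected, I put step 1 in balance after 0.0125 M had exchanged, which put incoming over leaving ligand at 0.333.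

That gave the balance ratio, the complex with two exchanged per complex with one exchanged when step 2 stands balanced, equal to K2 times incoming over leaving ligand: 0.140. Its level was a share of 87.7%, higher than the symmetric zero.

Held straight, cedar's early slope met that ratio at an estimated knee near 1.99 min, well before the end of the run. Past the knee I drew a slow decline, since the leaving ligand's half-life of 12 min by step 7 alone is longer than the knee. Its carry-off raises the ligand ratio gradually, so I committed to cedar lying a little under that level.

Birch repeats cedar's history along a tube. Oak's feed stops at 5.00 min, and the 5.00 min that remain of its run are longer than the knee estimated for cedar. I expected maple's spread of ages to cost less than the margin, so I expected no leader.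

The forecast gave oak 86%, cedar 85.6%, maple 84.9% and birch 85.6%, with best none, a cedar figure lower than my level. Its grounds included this: “Birch behaves exactly like cedar because plug flow matches a batch run”.

The simulation gave oak 85.8%, cedar 85.8%, maple 84.9% and birch 85.8%, with best none.

In cedar, with the other concentrations as charged and the forward step alone counted, the half-life of complex with one exchanged by step 2 was 4.9 min, against 140 min for complex with two exchanged by step 3, which is long beside the 10 min run. Read as a ratio, cedar's share gave 0.165 of the further-exchanged complexes per complex with one exchanged, 1.18 times the balance ratio. Maple's share gave 0.178, which is 1.27 times the balance ratio.

(The constants were drawn at random within sensible limits.)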